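**Remark:** the target has no stereocentre or stereoaxis (it is achiral), so there is no enantiomer to select; it is drawn as one of several equivalent enol tautomers. Ethoxyacetylene is used as its commercial solution in hexanes.

**Plan**
- Cut both ArCH2–C(ring) bonds between the bridging methylenes and the two outer trione rings: bis(aminomethyl)butyrylphloroglucinol 13 plus two molecules of propionylfilicinic acid 10.
- Cut the propionyl C–C bond of 10 to reach filicinic acid 9, then open its ring between C(=O) and the neighbouring CH and excise a C–C(O) two-carbon unit: cyclobutenone 4 plus ethoxyacetylene; 4 is dimethylketene plus ethoxyacetylene.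
- Enabling feature: the ring C(CH3)2 flanked by two oxygen-bearing carbons in a 1,3,5-trioxygenated six-membered ring maps onto dimethylketene plus two ynol ethers, and this quaternary carbon blocks aromatisation.
- Forward: [2+2] to the four-membered ring, its two-carbon expansion to the gem-dimethyl cyclohexadienone (both outer rings come from this one building block), hydrolysis, C-propionylation.
- The central arene comes from phloroglucinol: butyrylation, double aminomethylation, then union with two molecules of 10.
- Stereochemistry: none to set.

Key step: step 2

**Step 1**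
Reactants: 1 isobutyryl chloride; 2 ethoxyacetylene
Product: 4 3-ethoxy-4,4-dimethylcyclobut-2-en-1-one, via dimethylketene 3 (not isolated)
Conditions: Et3N (1.2 equiv), 2 (1.5 equiv), Et2O, 0 °C → reflux
Reagents that add atoms: none
Why: Et3N dehydrochlorinates 1 to dimethylketene, which should undergo the thermal ketene–ynol ether [2+2] cycloaddition with the ketene carbonyl carbon bonding to the nucleophilic CH terminus of 2, giving the 3-ethoxy-4,4-dialkylcyclobutenone.

**Step 2**
Reactants: 4 3-ethoxy-4,4-dimethylcyclobut-2-en-1-one; 2 ethoxyacetylene
Product: 8 3,5-diethoxy-6,6-dimethylcyclohexa-2,4-dien-1-one, via vinylketene 5 (not isolated), via 4-alkenylcyclobutenone 6 (not isolated), via dienylketene 7 (not isolated)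
Conditions: 2 (3 equiv), PhMe, sealed tube, 95 °C
Reagents that add atoms: none
Why: Proposed new method: heating should open the strained cyclobutenone 4 by 4π-electrocyclic cleavage of its C(=O)–C(CH3)2 bond to vinylketene 5, whose ketene C=C adds the ynol ether in a [2+2] to give 4-alkenylcyclobutenone 6, which reopens to dienylketene 7 and closes by 6π-electrocyclisation, so that the four ring carbons of 4 end up in a six-membered ring with the two alkyne carbons inserted between C1 and C2. The closest known reaction type is the Danheiser benzannulation of cyclobutenones with alkoxyalkynes, which normally ends in tautomerisation to a phenol; here the carbon that would have to lose a proton is the quaternary C(CH3)2, so the cascade should stop at the 6,6-dimethylcyclohexa-2,4-dienone, which is the oxidation pattern of the outer rings of the target. Ring closures: the transient four-membered ring of 6 by thermal ketene–alkyne [2+2], and the six-membered ring by thermal disrotatory 6π-electrocyclisation of 7 that re-forms a C(=O)–C(CH3)2 bond. No stereocentre appears in 8, since the single one in racemic 6 is destroyed on ring opening. The step needs [2+2] regiochemistry that places the three oxygens 1,3,5, which the polarisation of the partners secures (ketene electrophilic at the carbonyl carbon, ynol ether nucleophilic at its CH carbon). It also needs capture of 5 faster than its dimerisation or [1,5]-hydrogen shift from the cis methyl group, which excess 2 and the reversible ring opening (low stationary concentration of 5) should secure; only the isomer of 7 with the ketene and the terminal alkene cis can cyclise, the other reverts to 6.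

**Step 3**
Reactants: 8 3,5-diethoxy-6,6-dimethylcyclohexa-2,4-dien-1-one
Product: 9 filicinic acid (3,5-dihydroxy-4,4-dimethylcyclohexa-2,5-dien-1-one)
Conditions: 2 M aq HCl, THF, 50 °C
Reagents that add atoms: water, O
Why: acid hydrolysis of the enol ether and the vinylogous ester (C-protonation, addition of water, loss of ethanol) should give the enolised 2,2-dimethylcyclohexane-1,3,5-trione.

**Step 4**
Reactants: 9 filicinic acid
Product: 10 propionylfilicinic acid (3,5-dihydroxy-4,4-dimethyl-2-propanoylcyclohexa-2,5-dien-1-one)
Conditions: EtCOCl (1.1 equiv), AlCl3 (3 equiv), PhNO2, rt → 50 °C; aq HCl work-up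
Reagents that add atoms: propionyl chloride, CCC(Cl)=O
Why: Friedel–Crafts C-acylation at one of the two equivalent nucleophilic ring CH positions of the enolised trione should stop at the mono-acyl stage, because the chelated β-triketone formed is deactivated.

**Step 5**
Reactants: 11 phloroglucinol
Product: 12 butyrylphloroglucinol (1-(2,4,6-trihydroxyphenyl)butan-1-one)
Conditions: n-PrCOCl (1.0 equiv), AlCl3 (3.5 equiv), PhNO2/CH2Cl2, 0 → 50 °C; aq HCl work-up
Reagents that add atoms: butyryl chloride, CCCC(Cl)=O
Why: Friedel–Crafts acylation of the electron-rich arene should be mono-selective, since the first acyl group deactivates the ring.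

**Step 6**
Reactants: 12 butyrylphloroglucinol
Product: 13 1-{3,5-bis[(dimethylamino)methyl]-2,4,6-trihydroxyphenyl}butan-1-one
Conditions: Me2N+=CH2 I− (2.1 equiv), i-Pr2NEt (2.1 equiv), MeCN, 0 °C → rt
Reagents that add atoms: N,N-dimethylmethyleneiminium iodide (Eschenmoser's salt), C=[N+](C)C.[I-]
Why: Mannich aminomethylation (electrophilic aromatic substitution by the preformed iminium ion) should occupy the only two free ring positions of the phenolate.

**Step 7**
Reactants: 13 bis-Mannich base; 10 propionylfilicinic acid (2.2 equiv)
Product: 17 target (filixic acid PBP type trimer), via first o-quinone methide 14 (not isolated), via mono-coupled Mannich base 15 (not isolated), via second o-quinone methide 16 (not isolated)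
Conditions: 10 (2.2 equiv), 1,4-dioxane, 90 °C, N2 stream; dilute acid work-up
Reagents that add atoms: none
Why: the acidic triketone 10 protonates each benzylic amine, thermal elimination of Me2NH should give the o-quinone methide, and Michael addition of the enolate of 10 through its only free ring carbon with rearomatisation (Mannich-base alkylation of a 1,3-dicarbonyl) forms each methylene bridge in turn.

**Compound list**
1 | isobutyryl chloride | CC(C)C(Cl)=O | starting material
2 | ethoxyacetylene (ethyl ethynyl ether) | CCOC#C | starting material
3 | dimethylketene | CC(C)=C=O | intermediate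
4 | 3-ethoxy-4,4-dimethylcyclobut-2-en-1-one | CCOC1=CC(=O)C1(C)C | intermediate
5 | 3-ethoxy-4-methylpenta-1,3-dien-1-one (vinylketene) | CCOC(C=C=O)=C(C)C | intermediate
6 | 3-ethoxy-4-(1-ethoxy-2-methylprop-1-en-1-yl)cyclobut-2-en-1-one (racemic, transient) | CCOC1=CC(=O)C1C(OCC)=C(C)C | intermediate
7 | (3E)-3,5-diethoxy-6-methylhepta-1,3,5-trien-1-one (dienylketene) | O=C=C/C(OCC)=C\C(OCC)=C(C)C | intermediate
8 | 3,5-diethoxy-6,6-dimethylcyclohexa-2,4-dien-1-one (filicinic acid diethyl ether) | CCOC1=CC(=O)C(C)(C)C(OCC)=C1 | intermediate
9 | filicinic acid (3,5-dihydroxy-4,4-dimethylcyclohexa-2,5-dien-1-one) | CC1(C)C(O)=CC(=O)C=C1O | intermediate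
10 | propionylfilicinic acid (3,5-dihydroxy-4,4-dimethyl-2-propanoylcyclohexa-2,5-dien-1-one) | CCC(=O)C1=C(O)C(C)(C)C(O)=CC1=O | intermediate
11 | phloroglucinol | Oc1cc(O)cc(O)c1 | starting material
12 | butyrylphloroglucinol (1-(2,4,6-trihydroxyphenyl)butan-1-one) | CCCC(=O)c1c(O)cc(O)cc1O | intermediate
13 | 1-{3,5-bis[(dimethylamino)methyl]-2,4,6-trihydroxyphenyl}butan-1-one | CCCC(=O)c1c(O)c(CN(C)C)c(O)c(CN(C)C)c1O | intermediate
14 | first o-quinone methide (13 minus Me2NH) | CCCC(=O)C1=C(O)C(CN(C)C)=C(O)C(=C)C1=O | intermediate
15 | mono-coupled Mannich base (one methylene bridge to a propionylfilicinic acid unit, one CH2NMe2 arm) | CCCC(=O)c1c(O)c(CN(C)C)c(O)c(CC2=C(O)C(C)(C)C(O)=C(C(=O)CC)C2=O)c1O | intermediate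
16 | second o-quinone methide (15 minus Me2NH) | CCCC(=O)C1=C(O)C(CC2=C(O)C(C)(C)C(O)=C(C(=O)CC)C2=O)=C(O)C(=C)C1=O | intermediate
17 | 2,2'-[(5-butanoyl-2,4,6-trihydroxy-1,3-phenylene)bis(methylene)]bis(3,5-dihydroxy-4,4-dimethyl-6-propanoylcyclohexa-2,5-dien-1-one) | CCCC(=O)c1c(O)c(CC2=C(O)C(C)(C)C(O)=C(C(=O)CC)C2=O)c(O)c(CC2=C(O)C(C)(C)C(O)=C(C(=O)CC)C2=O)c1O | target

**Totals**
Total step count: 7. Longest linear sequence: 5 steps (steps 1, 2, 3, 4, 7); the central unit takes 3 (steps 5, 6, 7).

**Steps most likely to fail**

Step 2 (Proposed new method). The 3-alkoxy group may make ring opening of 4 slow. The vinylketene may then be lost to a [1,5]-hydrogen shift from its cis methyl group, to ketene dimerisation, or to reaction with ketene formed by retro-ene fragmentation of ethoxyacetylene at the required temperature. Fallback by known chemistry, which takes the six-membered ring from an arene instead: setting out from 11, Friedel–Crafts acylation with propionyl chloride/AlCl3 should give 1-(2,4,6-trihydroxyphenyl)propan-1-one F1. Dearomative C,C-dimethylation of F1 with MeI/NaOMe in MeOH should give propionylfilicinic acid, and the route is rejoined at 10 (before step 7).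

Step 7. The o-quinone methides may dimerise or oligomerise instead of being captured. The methylene bridges may also migrate between partners by retro-Michael fragmentation, giving scrambled oligomers, and the second coupling may stall. Fallback with reversed polarity: setting out from 10, aminomethylation with Eschenmoser's salt (i-Pr2NEt, MeCN) should give 2-[(dimethylamino)methyl]-3,5-dihydroxy-4,4-dimethyl-6-propanoylcyclohexa-2,5-dien-1-one F2. Heating F2 (2.1 equiv) with 12 in dioxane should release 5-hydroxy-4,4-dimethyl-2-methylidene-6-propanoylcyclohex-5-ene-1,3-dione F3, so the electrophile now sits on the outer ring. The free ring CH of 12 should capture F3 to give the mono-bridged dimer 2-[(3-butanoyl-2,4,6-trihydroxyphenyl)methyl]-3,5-dihydroxy-4,4-dimethyl-6-propanoylcyclohexa-2,5-dien-1-one F4, and a second F3 then gives 17, where the route ends.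

Step 6. Aminomethylation may stop at mixtures of mono- and bis-adduct, and the product may lose amine prematurely on isolation and oligomerise. Fallback without any Mannich base: setting out from 12, a three-component condensation with 10 (2 equiv) and aqueous formaldehyde (2 equiv) in dilute aqueous KOH at rt, under conditions where the methylene bridges equilibrate, followed by acidification and crystallisation, should give 17 directly; this replaces steps 6 and 7.

**Further compounds**
F1 | step 2 | 1-(2,4,6-trihydroxyphenyl)propan-1-one | CCC(=O)c1c(O)cc(O)cc1O
F2 | step 7 | 2-[(dimethylamino)methyl]-3,5-dihydroxy-4,4-dimethyl-6-propanoylcyclohexa-2,5-dien-1-one | CCC(=O)C1=C(O)C(C)(C)C(O)=C(CN(C)C)C1=O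
F3 | step 7 | 5-hydroxy-4,4-dimethyl-2-methylidene-6-propanoylcyclohex-5-ene-1,3-dione | CCC(=O)C1=C(O)C(C)(C)C(=O)C(=C)C1=O
F4 | step 7 | 2-[(3-butanoyl-2,4,6-trihydroxyphenyl)methyl]-3,5-dihydroxy-4,4-dimethyl-6-propanoylcyclohexa-2,5-dien-1-one | CCCC(=O)c1c(O)cc(O)c(CC2=C(O)C(C)(C)C(O)=C(C(=O)CC)C2=O)c1O
F0 | step 6 | none | none
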